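The earlier runs and the new flask come from a simulation for an exercise, and the scatter is random.

Late times were my way in: the larch flask holds the charge of the oak run and is simply read later, at 75 min.

common to all: Cat 0.00500 M
- oak: Sub 1.00 M; Rgt 1.00 M
- maple: Sub 0.600 M; Rgt 0.600 M
- elm: Sub 0.500 M; Rgt 1.00 M
- ash: Sub 1.00 M; Rgt 3.00 M
- larch: Sub 1.00 M; Rgt 1.00 M; time 75 min

- oak run (time / min: [Prd] / M): 1.1: 0.069; 3.4: 0.181; 6.4: 0.291; 10: 0.401; 15: 0.505; 20: 0.563; 25: 0.612
- maple run (time / min: [Prd] / M): 1.1: 0.040; 3.4: 0.113; 6.4: 0.191; 10: 0.249; 15: 0.309; 20: 0.352; 25: 0.379
- elm run (time / min: [Prd] / M): 1.1: 0.046; 3.4: 0.123; 6.4: 0.191; 10: 0.229; 15: 0.289; 20: 0.305; 25: 0.340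
- ash run (time / min: [Prd] / M): 1.1: 0.073; 3.4: 0.205; 6.4: 0.319; 10: 0.415; 15: 0.498; 20: 0.542; 25: 0.563

(standard deviation of a reading: 0.005 M)

- Overall: Sub + Rgt -> Prd, with Cat as catalyst.
- Constant volume, constant temperature.
- Bound and free are read together.
- "The second partner" is Rgt.
- An order is taken over about fifteen percent of the charge, up and down.

1. reaction order in [Rgt] at the outset, round the charge of the oak run, defined at two percent of the Sub turned into Prd
2. reaction order in [Sub] at the outset, round the charge of the oak run, defined at two percent of the Sub turned into Prd (one fixed amount of Prd, the same in the runs compared)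
3. the maple run starts with 0.400 M less of Sub and of Rgt than the oak run, and with no Prd. Compared where both hold the same amount of Sub, once fifteen percent of what the maple run was charged with has turned into Prd, is the maple run faster, slower or alike (within a tenth)?
4. Prd in the larch run at 75 min, as a share of the Sub charged

I followed the oak run slowly. In the first instants it moved fast: after 1.1 min, 6.90% of its Sub stood as Prd. In the middle of the oak run, between 10 min and 15 min, the Prd share rose at 0.0208 min⁻¹. Over the last readings of the oak run, between 20 min and 25 min, it rose at 0.00980 min⁻¹. So the read rate of the oak run fell to half, while its unreacted Sub fell to 0.754 of its value. The ash run, with 3.00 M of Rgt against 1.00 M, stood lower than the oak run at 25 min. I suspected a fading that goes with time (catalyst deactivation, in the usual term).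

From the two rates of the oak run, 10.0 min apart, I kept one number, 13.3 min: the time in which the late rate falls by the factor e, my tail time. It is a reading and carries the scatter. At 22.5 min, the middle of the last interval, 58.7% of the oak charge was already Prd by the readings, so I reckoned just the correction. A rate that decays exponentially adds its present value times the time constant, less the piece beyond the time asked. That tail came to 12.8%, and my figure for the larch run was 71.5%.

The forecast gave 0.3 for the order in Rgt and 0.55 for the order in Sub. It called the maple run faster and put the larch run at 74%. Of the ash run standing lower than the oak run late on, it wrote that this “points to time-driven catalyst death”. My figure lay below the forecast's.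

The flask gave orders of 0.41 in Rgt and 0.49 in Sub. The maple run was faster, by a rate ratio of 1.8 over the oak run where both hold the same amount of Sub, and the larch run reached 72.8%, 1.3 percentage points above my figure.

    Cat + Sub → X + Byp (29.16 M⁻¹ min⁻¹)
    X + Rgt → Prd + Cat (32.28 M⁻¹ min⁻¹)
    Cat → Z (0.09840 min⁻¹)
    Sub + Rgt ⇌ Sub.Rgt, settled at all times (0.2300 M⁻¹)

The larch run stops short of its charge mainly through the step from Cat to Z: without that step the same run reaches 99.5%. I carried the tail time to the elm run. Around 20 min the elm readings stood at 62.3% of its charge, rising at 0.0102 min⁻¹, so its tail came to 13.6% of that charge. Followed backwards, that exponential crosses half of the elm charge at 11.4 min; the elm run got there at 11.0 min.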